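The runs are calculated with constants of no real substance, noise included.

Time is the hard question.

| setting | Friday's | Saturday's | Monday's | flask |
|---|---|---|---|---|
| solid substrate | 0.053 M | 0.053 M | 0.080 M | 0.053 M |
| enzyme | 62 µM | 97 µM | 44 µM | 44 µM |
| remark | run made earlier | run made earlier | run made earlier |  |
| time |  |  |  | 4.0 d |

| run | time / d | target / % |
|---|---|---|
| Friday's | 0.0347 | 29 |
| Friday's | 0.104 | 48 |
| Friday's | 0.333 | 48 |
| Friday's | 1.04 | 47 |
| Friday's | 3.00 | 50 |
| Saturday's | 0.0347 | 28 |
| Saturday's | 0.104 | 46 |
| Saturday's | 0.333 | 45 |
| Saturday's | 1.04 | 48 |
| Saturday's | 3.00 | 47 |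
| Monday's | 0.0347 | 18 |
| Monday's | 0.104 | 48 |
| Monday's | 0.333 | 46 |
| Monday's | 1.04 | 49 |
| Monday's | 3.00 | 49 |

(standard deviation of a reading: 1.5 percentage points)

1. the best time, 4.0 d at the latest, for target
2. the amount of target, in percent of the solid substrate charged, at that time

- given per volume of solution although it is solid: solid substrate
- what was read earlier has a scatter of 1.5 percentage points, one standard deviation
- at the start none of the solid substrate is in solution

We first ask which numbers matter, working in logarithms. Friday's and Saturday's target shares at 0.0347 d give an apparent reaction order in enzyme of −0.0784, so going from Friday's enzyme to the flask's 44 µM changes that share by a factor of 1.03. Monday's run differs from Friday's in enzyme as well as in charge; setting that small enzyme factor aside, the pair gives an order of −1.16 in the charge, so we carry over the amount made rather than its share, and Monday's reading becomes 27.2 % at the flask's charge. Our time goes with the late share to the power one and with the early share to the power minus one, so these two must be known well. The readings from 1.04 d on give a late share of 48.3 %, and the early share averages 28.1 %, a pace of 8.09 d⁻¹. We commit to 48.3 % at 0.0598 d, the fill time: the late share divided by the early pace.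

The forecast gives 48 % at 0.1 d, waiting for “the first time at which a plateau was actually measured”; our time is earlier.

The flask gives 51.6 % at 0.0665 d.

    starting material + enzyme → target + enzyme, rate k1*[starting material]^2*[enzyme]/(1 + ([starting material]/Kh1)^2) (22.0 mM, k = 7.80 × 10⁵ L² mol⁻² s⁻¹)
    solid substrate ⇌ starting material, rate k2*(cs2 - [starting material]) while solid is left; crystals form when [starting material] > cs2 (solubility = 27.0 mM, k = 3.50 × 10⁻⁴ s⁻¹)
    target ⇌ isomer of the product (K = 1.10, k = 0.00110 s⁻¹)

At 0.0664 d the flask's solid substrate stands at 0 %, and target stands at 51.6 %, against 47.6 % at 4.00 d. Suppose target arrives evenly over the fill time while relaxing with half-life 0.0917 h. With x as ln(2) times the fill time over that half-life, the peak is the end share of target plus the end share of the isomer of the product times (1 − e^(−x))/x. For the flask, x is 10.8, and the reckoned peak is 52.4 %. For a neighbouring flask with 0.013 M of solid substrate, taking the same pace in amount, the reckoned fill time is 0.0147 d, x is 2.66, and the reckoned peak is 65.9 %; that neighbouring flask reaches 62.8 %.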